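C2 of ring C of the lower (epigallocatechin) unit bears O1 and the ipso carbon C1' of ring B, so it is a masked acyl carbon. The route cuts the C2–C1' bond at the ketone level: a ring B arylmagnesium bromide adds to a Weinreb amide that already carries the complete epiafzelechin-(4β→6) upper unit, the ring A phenol that becomes O1 and the C3 oxygen centre from (R)-glycidate. This single step unites both halves as an α-silyloxy aryl ketone; reductive etherification then closes ring C and sets C2 cis to C3–O. One bromolactone serves both flavan units, and the C8 bromines direct the 4→6 linkage.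

Key step: step 16

Remark: flavan numbering (O1, C2–C4, C4a–C8a, ring B primed) is used for both units; "upper" is the epiafzelechin unit, "lower" the epigallocatechin unit; 4β means trans to the C3 oxygen of the upper unit; Bn = benzyl, TBS = tert-butyldimethylsilyl, MOM = methoxymethyl.

Step 1
Reactants: 1 3,5-bis(benzyloxy)phenol
Product: 2 3,5-bis(benzyloxy)-2,6-dibromophenol
Conditions: NBS (2.05 equiv), i-Pr2NH (0.1 equiv), CH2Cl2, −20 → 0 °C
Reagents that add atoms: N-bromosuccinimide, O=C1CCC(=O)N1Br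
Why: Amine-catalysed electrophilic bromination of a phenol delivers bromine through the hydrogen-bonded N-bromoamine to the two positions ortho to OH, in preference to the para position that is flanked by two benzyloxy groups.

Step 2
Reactants: 2 3,5-bis(benzyloxy)-2,6-dibromophenol
Product: 3 1,5-bis(benzyloxy)-2,4-dibromo-3-(methoxymethoxy)benzene
Conditions: MOMCl, K2CO3, acetone, rt
Reagents that add atoms: chloromethyl methyl ether, COCCl
Why: Williamson O-alkylation of the acidic dibromophenol masks the oxygen that becomes O1 and leaves two equivalent C–Br bonds.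

Step 3
Reactants: 3 1,5-bis(benzyloxy)-2,4-dibromo-3-(methoxymethoxy)benzene; 4 methyl (2R)-oxirane-2-carboxylate
Product: 7 methyl (2R)-3-[4,6-bis(benzyloxy)-3-bromo-2-(methoxymethoxy)phenyl]-2-hydroxypropanoate, via aryllithium 5 (not isolated), via arylmagnesium bromide 6 (not isolated)
Conditions: n-BuLi (1.0 equiv), THF, −78 °C; MgBr2·OEt2; CuI (10 mol%), 4, −40 → −10 °C; aq NH4Cl
Reagents that add atoms: none
Why: Bromine–lithium exchange on one of the two equivalent bromides and copper-catalysed SN2 opening of the epoxide at its CH2 carbon attach the three-carbon chain, while the (2R) centre of 4, which becomes C3 of both flavan units, is not touched.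

Step 4
Reactants: 7 methyl (2R)-3-[4,6-bis(benzyloxy)-3-bromo-2-(methoxymethoxy)phenyl]-2-hydroxypropanoate
Product: 9 (3R)-5,7-bis(benzyloxy)-8-bromo-3-hydroxychroman-2-one, via phenol ester 8 (not isolated)
Conditions: HCl (cat.), MeOH, 45 °C; evaporate; TsOH·H2O (cat.), toluene, 80 °C
Reagents that add atoms: none
Why: Acid-catalysed acetal exchange frees the phenol and acid-catalysed lactonisation onto the methyl ester ties it up again, so the C3 hydroxyl should be the only free OH.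

Step 5
Reactants: 9 (3R)-5,7-bis(benzyloxy)-8-bromo-3-hydroxychroman-2-one
Product: 10 (3R)-5,7-bis(benzyloxy)-8-bromo-3-[(tert-butyldimethylsilyl)oxy]chroman-2-one
Conditions: TBSOTf, 2,6-lutidine, CH2Cl2, −78 → 0 °C
Reagents that add atoms: tert-butyldimethylsilyl trifluoromethanesulfonate, CC(C)(C)[Si](C)(C)OS(=O)(=O)C(F)(F)F
Why: Silylation of the secondary alcohol with a silyl triflate and a hindered pyridine base should not open or enolise the aryl lactone, and the bulky silyl ether later shields one face of ring C.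

Step 6
Reactants: 10 (3R)-5,7-bis(benzyloxy)-8-bromo-3-[(tert-butyldimethylsilyl)oxy]chroman-2-one
Product: 11 (2R)-3-[4,6-bis(benzyloxy)-3-bromo-2-hydroxyphenyl]-2-[(tert-butyldimethylsilyl)oxy]-N-methoxy-N-methylpropanamide
Conditions: MeNH(OMe)·HCl, i-PrMgCl, THF, −20 °C; aq NH4Cl
Reagents that add atoms: N,O-dimethylhydroxylamine hydrochloride, CNOC.Cl
Why: Aminolysis of the activated aryl lactone by the chloromagnesium amide (Weinreb amide formation) gives the acylating group and frees the ring A phenol in one step without epimerising C3.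

Step 7
Reactants: 9 (3R)-5,7-bis(benzyloxy)-8-bromo-3-hydroxychroman-2-one
Product: 12 (3R)-3,5,7-tris(benzyloxy)-8-bromochroman-2-one
Conditions: BnBr, Ag2O, 4 Å MS, CH2Cl2, rt, dark
Reagents that add atoms: benzyl bromide, BrCc1ccccc1
Why: Silver-oxide-mediated O-benzylation is neutral, so the α-hydroxy lactone should be etherified without enolisation; this benzyl ether keeps the upper C3 oxygen from being acylated later.

Step 8
Reactants: 12 (3R)-3,5,7-tris(benzyloxy)-8-bromochroman-2-one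
Product: 13 (2R)-2-(benzyloxy)-3-[4,6-bis(benzyloxy)-3-bromo-2-hydroxyphenyl]-N-methoxy-N-methylpropanamide
Conditions: MeNH(OMe)·HCl, i-PrMgCl, THF, −20 °C; aq NH4Cl
Reagents that add atoms: N,O-dimethylhydroxylamine hydrochloride, CNOC.Cl
Why: The same lactone aminolysis as in step 6 gives the Weinreb amide and the free phenol of the upper unit.

Step 9
Reactants: 13 (2R)-2-(benzyloxy)-3-[4,6-bis(benzyloxy)-3-bromo-2-hydroxyphenyl]-N-methoxy-N-methylpropanamide; 14 1-(benzyloxy)-4-bromobenzene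
Product: 17 (2R)-2-(benzyloxy)-3-[4,6-bis(benzyloxy)-3-bromo-2-hydroxyphenyl]-1-[4-(benzyloxy)phenyl]propan-1-one, via Grignard reagent 15 (not isolated), via chelated tetrahedral adduct 16 (not isolated)
Conditions: 14, Mg, THF, 50 °C; 13, t-BuMgCl (1.05 equiv), THF, −20 °C, then the Grignard solution (1.5 equiv), 0 °C → rt; aq NH4Cl, 0 °C
Reagents that add atoms: none
Why: Weinreb ketone synthesis: the magnesium chelate of the adduct should survive until the quench, so one aryl group adds and the masked carbonyl cannot enolise towards C3.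

Step 10
Reactants: 17 (2R)-2-(benzyloxy)-3-[4,6-bis(benzyloxy)-3-bromo-2-hydroxyphenyl]-1-[4-(benzyloxy)phenyl]propan-1-one
Product: 19 (2R,3R)-3,5,7-tris(benzyloxy)-2-[4-(benzyloxy)phenyl]-8-bromochroman, via oxocarbenium triflate 18 (not isolated)
Conditions: Et3SiH (3 equiv), TMSOTf (0.3 equiv), CH2Cl2, −78 → −20 °C
Reagents that add atoms: none
Why: Reductive etherification: the phenol closes onto the ketone (6-exo-trig) and ionises to the 2-aryl oxocarbenium ion 18, whose C3 benzyloxy group sits pseudoaxial to avoid A(1,2) strain with the coplanar aryl group, so hydride should add to C2 from the opposite face and give the 2,3-cis flavan.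

Step 11
Reactants: 19 (2R,3R)-3,5,7-tris(benzyloxy)-2-[4-(benzyloxy)phenyl]-8-bromochroman
Product: 20 (2R,3R,4S)-3,5,7-tris(benzyloxy)-2-[4-(benzyloxy)phenyl]-8-bromo-4-(2-ethoxyethoxy)chroman
Conditions: DDQ (2 equiv), 2-ethoxyethanol (5 equiv), CH2Cl2, rt
Reagents that add atoms: 2-ethoxyethanol, CCOCCO
Why: DDQ abstracts hydride from C4, which is benzylic to the 5,7-dioxygenated ring A, and the alcohol should trap the cation trans to the C3 benzyloxy group (oxidative benzylic etherification).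

Step 12
Reactants: 20 (2R,3R,4S)-3,5,7-tris(benzyloxy)-2-[4-(benzyloxy)phenyl]-8-bromo-4-(2-ethoxyethoxy)chroman; 11 (2R)-3-[4,6-bis(benzyloxy)-3-bromo-2-hydroxyphenyl]-2-[(tert-butyldimethylsilyl)oxy]-N-methoxy-N-methylpropanamide
Product: 21 (2R)-3-{4,6-bis(benzyloxy)-3-bromo-2-hydroxy-5-[3,5,7,4'-tetra-O-benzyl-8-bromo-(−)-epiafzelechin-4β-yl]phenyl}-2-[(tert-butyldimethylsilyl)oxy]-N-methoxy-N-methylpropanamide
Conditions: TMSOTf (0.5 equiv), 11 (1.5 equiv), CH2Cl2, −78 → −40 °C; Et3N quench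
Reagents that add atoms: none
Why: Friedel–Crafts alkylation by the flavan-4-yl cation: the only unsubstituted ring carbon of 11 (para to the free phenol, the ortho position being blocked by bromine) attacks anti to the C3 benzyloxy and C2 aryl groups, which should set the 4β (3,4-trans) centre, and the C8 bromine of 20 suppresses its self-condensation.

Step 13
Reactants: 22 5-bromo-2,3-dihydroxybenzaldehyde
Product: 23 2,3-bis(benzyloxy)-5-bromobenzaldehyde
Conditions: BnBr (2.2 equiv), K2CO3, DMF, 60 °C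
Reagents that add atoms: benzyl bromide, BrCc1ccccc1
Why: Williamson benzylation of both phenols protects the two oxygens that stay free in the target (4'-OH and 5'-OH).

Step 14
Reactants: 23 2,3-bis(benzyloxy)-5-bromobenzaldehyde
Product: 25 2,3-bis(benzyloxy)-5-bromophenol, via aryl formate 24 (not isolated)
Conditions: mCPBA, CH2Cl2, rt; then K2CO3 (cat.), MeOH, rt
Reagents that add atoms: 3-chloroperbenzoic acid, O=C(OO)c1cccc(Cl)c1
Why: Baeyer–Villiger oxidation of the ortho-alkoxy benzaldehyde proceeds by migration of the electron-rich aryl group, and methanolysis of the formate should give the phenol that becomes the 3'-oxygen.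

Step 15
Reactants: 25 2,3-bis(benzyloxy)-5-bromophenol
Product: 26 [2,3-bis(benzyloxy)-5-bromophenoxy](tert-butyl)dimethylsilane
Conditions: TBSCl, imidazole, DMF, rt
Reagents that add atoms: tert-butyldimethylsilyl chloride, CC(C)(C)[Si](C)(C)Cl
Why: Silylation marks the one ring B oxygen that is to carry a galloyl group and is stable to Grignard formation.

Step 16
Reactants: 26 [2,3-bis(benzyloxy)-5-bromophenoxy](tert-butyl)dimethylsilane; 21 (2R)-3-{4,6-bis(benzyloxy)-3-bromo-2-hydroxy-5-[3,5,7,4'-tetra-O-benzyl-8-bromo-(−)-epiafzelechin-4β-yl]phenyl}-2-[(tert-butyldimethylsilyl)oxy]-N-methoxy-N-methylpropanamide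
Product: 29 (2R)-1-[3,4-bis(benzyloxy)-5-[(tert-butyldimethylsilyl)oxy]phenyl]-3-{4,6-bis(benzyloxy)-3-bromo-2-hydroxy-5-[3,5,7,4'-tetra-O-benzyl-8-bromo-(−)-epiafzelechin-4β-yl]phenyl}-2-[(tert-butyldimethylsilyl)oxy]propan-1-one, via Grignard reagent 27 (not isolated), via chelated tetrahedral adduct 28 (not isolated)
Conditions: 26, Mg, THF, 50 °C; 21, t-BuMgCl (1.05 equiv), THF, −20 °C, then the Grignard solution (2 equiv), 0 °C → rt; aq NH4Cl, 0 °C
Reagents that add atoms: none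
Why: After t-BuMgCl has turned the ring A phenol of 21 into its magnesium salt, the aryl carbon of 27 adds to the amide carbonyl and the N-methoxy oxygen holds magnesium in a five-membered chelate (28), which should collapse to ketone 29 only on aqueous quench. The closest known reaction type is the Weinreb ketone synthesis with an α-silyloxy amide and an electron-rich arylmagnesium halide. The step forms the bond between C2 of ring C and C1' of ring B of the lower unit and so joins the ring B fragment to the fragment that holds the upper unit, ring A and C3; it closes no ring, ring C being closed through this same carbon in step 17 by 6-exo-trig attack of O1. No new stereocentre arises here: C2 stays a carbonyl carbon until step 17, where the C3 silyloxy group controls it, and the existing C3 centre is safe because the carbonyl stays masked as the chelate under the basic conditions. The selectivities needed are single addition, secured by the chelate, and attack at the amide in the presence of two aryl bromides, secured by a Grignard reagent that does not exchange with these electron-rich bromides at or below room temperature.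

Step 17
Reactants: 29 (2R)-1-[3,4-bis(benzyloxy)-5-[(tert-butyldimethylsilyl)oxy]phenyl]-3-{4,6-bis(benzyloxy)-3-bromo-2-hydroxy-5-[3,5,7,4'-tetra-O-benzyl-8-bromo-(−)-epiafzelechin-4β-yl]phenyl}-2-[(tert-butyldimethylsilyl)oxy]propan-1-one
Product: 31 3,5,7,4'-tetra-O-benzyl-8-bromo-(−)-epiafzelechin-(4β→6)-[5,7,4',5'-tetra-O-benzyl-8-bromo-3,3'-bis-O-(tert-butyldimethylsilyl)-(−)-epigallocatechin], via oxocarbenium triflate 30 (not isolated)
Conditions: Et3SiH (5 equiv), TMSOTf (0.3 equiv), CH2Cl2, −78 → −30 °C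
Reagents that add atoms: none
Why: Reductive etherification as in step 10: the only free phenol (O1, para to the upper unit) closes onto the ketone (6-exo-trig), which fixes the 4→6 connectivity, and hydride should add to oxocarbenium ion 30 anti to the pseudoaxial C3 silyloxy group to set C2 (2R) cis to C3–O, under the low temperature and catalytic acid that the interflavan bond already withstood in step 12.

Step 18
Reactants: 31 3,5,7,4'-tetra-O-benzyl-8-bromo-(−)-epiafzelechin-(4β→6)-[5,7,4',5'-tetra-O-benzyl-8-bromo-3,3'-bis-O-(tert-butyldimethylsilyl)-(−)-epigallocatechin]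
Product: 32 3,5,7,4'-tetra-O-benzyl-8-bromo-(−)-epiafzelechin-(4β→6)-[5,7,4',5'-tetra-O-benzyl-8-bromo-(−)-epigallocatechin]
Conditions: HF·pyridine, THF/pyridine, 0 °C → rt
Reagents that add atoms: none
Why: Fluoride-driven cleavage of the aryl and the secondary alkyl silyl ether under buffered conditions should free exactly the two oxygens to be acylated (lower 3-OH and 3'-OH), while benzyl ethers, aryl bromides and the interflavan bond stay.

Step 19
Reactants: 32 3,5,7,4'-tetra-O-benzyl-8-bromo-(−)-epiafzelechin-(4β→6)-[5,7,4',5'-tetra-O-benzyl-8-bromo-(−)-epigallocatechin]; 33 3,4,5-tris(benzyloxy)benzoic acid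
Product: 34 3,5,7,4'-tetra-O-benzyl-8-bromo-(−)-epiafzelechin-(4β→6)-[5,7,4',5'-tetra-O-benzyl-8-bromo-(−)-epigallocatechin 3,3'-bis-O-(3,4,5-tris(benzyloxy)benzoate)]
Conditions: 33 (3 equiv), DCC, DMAP (cat.), CH2Cl2, rt
Reagents that add atoms: none
Why: Steglich esterification should acylate both the C3 secondary alcohol and the 3'-phenol, the upper C3 oxygen being a benzyl ether.

Step 20
Reactants: 34 3,5,7,4'-tetra-O-benzyl-8-bromo-(−)-epiafzelechin-(4β→6)-[5,7,4',5'-tetra-O-benzyl-8-bromo-(−)-epigallocatechin 3,3'-bis-O-(3,4,5-tris(benzyloxy)benzoate)]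
Product: 35 (−)-epiafzelechin-(4β→6)-(−)-epigallocatechin 3,3'-di-O-gallate (CNP0290965.1)
Conditions: H2 (1 atm), Pd(OH)2/C, NaOAc (2.2 equiv), THF/MeOH/H2O, rt
Reagents that add atoms: none
Why: Hydrogenolysis should remove the fourteen benzyl ethers and both C8 bromines in one operation, and the acetate buffer takes up HBr so that neither the interflavan bond nor the phenolic gallate meets strong acid or base.

Compound list
1 | 3,5-bis(benzyloxy)phenol | Oc1cc(OCc2ccccc2)cc(OCc2ccccc2)c1 | starting material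
2 | 3,5-bis(benzyloxy)-2,6-dibromophenol | Oc1c(Br)c(OCc2ccccc2)cc(OCc2ccccc2)c1Br | intermediate
3 | 1,5-bis(benzyloxy)-2,4-dibromo-3-(methoxymethoxy)benzene | COCOc1c(Br)c(OCc2ccccc2)cc(OCc2ccccc2)c1Br | intermediate
4 | methyl (2R)-oxirane-2-carboxylate (methyl (R)-glycidate) | COC(=O)[C@H]1CO1 | starting material
5 | [4,6-bis(benzyloxy)-3-bromo-2-(methoxymethoxy)phenyl]lithium | [Li]c1c(OCOC)c(Br)c(OCc2ccccc2)cc1OCc1ccccc1 | intermediate
6 | [4,6-bis(benzyloxy)-3-bromo-2-(methoxymethoxy)phenyl]magnesium bromide | Br[Mg]c1c(OCOC)c(Br)c(OCc2ccccc2)cc1OCc1ccccc1 | intermediate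
7 | methyl (2R)-3-[4,6-bis(benzyloxy)-3-bromo-2-(methoxymethoxy)phenyl]-2-hydroxypropanoate | COC(=O)[C@H](O)Cc1c(OCOC)c(Br)c(OCc2ccccc2)cc1OCc1ccccc1 | intermediate
8 | methyl (2R)-3-[4,6-bis(benzyloxy)-3-bromo-2-hydroxyphenyl]-2-hydroxypropanoate | COC(=O)[C@H](O)Cc1c(O)c(Br)c(OCc2ccccc2)cc1OCc1ccccc1 | intermediate
9 | (3R)-5,7-bis(benzyloxy)-8-bromo-3-hydroxychroman-2-one | O=C1Oc2c(Br)c(OCc3ccccc3)cc(OCc3ccccc3)c2C[C@H]1O | intermediate
10 | (3R)-5,7-bis(benzyloxy)-8-bromo-3-[(tert-butyldimethylsilyl)oxy]chroman-2-one | O=C1Oc2c(Br)c(OCc3ccccc3)cc(OCc3ccccc3)c2C[C@H]1O[Si](C)(C)C(C)(C)C | intermediate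
11 | (2R)-3-[4,6-bis(benzyloxy)-3-bromo-2-hydroxyphenyl]-2-[(tert-butyldimethylsilyl)oxy]-N-methoxy-N-methylpropanamide | CON(C)C(=O)[C@H](O[Si](C)(C)C(C)(C)C)Cc1c(O)c(Br)c(OCc2ccccc2)cc1OCc1ccccc1 | intermediate
12 | (3R)-3,5,7-tris(benzyloxy)-8-bromochroman-2-one | O=C1Oc2c(Br)c(OCc3ccccc3)cc(OCc3ccccc3)c2C[C@H]1OCc1ccccc1 | intermediate
13 | (2R)-2-(benzyloxy)-3-[4,6-bis(benzyloxy)-3-bromo-2-hydroxyphenyl]-N-methoxy-N-methylpropanamide | CON(C)C(=O)[C@H](OCc1ccccc1)Cc1c(O)c(Br)c(OCc2ccccc2)cc1OCc1ccccc1 | intermediate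
14 | 1-(benzyloxy)-4-bromobenzene | Brc1ccc(OCc2ccccc2)cc1 | starting material
15 | [4-(benzyloxy)phenyl]magnesium bromide | Br[Mg]c1ccc(OCc2ccccc2)cc1 | intermediate
16 | chelated tetrahedral adduct of 13 and 15: bromomagnesium alkoxide of the N-methoxy-N-methyl hemiaminal, ring A phenol as chloromagnesium salt, (2R) at the benzyloxy carbon, new carbon unassigned | CON(C)C(O[Mg]Br)(c1ccc(OCc2ccccc2)cc1)[C@H](OCc1ccccc1)Cc1c(O[Mg]Cl)c(Br)c(OCc2ccccc2)cc1OCc1ccccc1 | intermediate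
17 | (2R)-2-(benzyloxy)-3-[4,6-bis(benzyloxy)-3-bromo-2-hydroxyphenyl]-1-[4-(benzyloxy)phenyl]propan-1-one | O=C(c1ccc(OCc2ccccc2)cc1)[C@H](OCc1ccccc1)Cc1c(O)c(Br)c(OCc2ccccc2)cc1OCc1ccccc1 | intermediate
18 | (3R)-3,5,7-tris(benzyloxy)-2-[4-(benzyloxy)phenyl]-8-bromo-3,4-dihydrochromenylium trifluoromethanesulfonate (cyclic 2-aryl oxocarbenium ion) | C1c2c(OCc3ccccc3)cc(OCc3ccccc3)c(Br)c2[O+]=C(c2ccc(OCc3ccccc3)cc2)[C@@H]1OCc1ccccc1.[O-]S(=O)(=O)C(F)(F)F | intermediate
19 | (2R,3R)-3,5,7-tris(benzyloxy)-2-[4-(benzyloxy)phenyl]-8-bromochroman (3,5,7,4'-tetra-O-benzyl-8-bromo-(−)-epiafzelechin, 2,3-cis) | C1c2c(OCc3ccccc3)cc(OCc3ccccc3)c(Br)c2O[C@H](c2ccc(OCc3ccccc3)cc2)[C@@H]1OCc1ccccc1 | intermediate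
20 | (2R,3R,4S)-3,5,7-tris(benzyloxy)-2-[4-(benzyloxy)phenyl]-8-bromo-4-(2-ethoxyethoxy)chroman (2,3-cis, 3,4-trans, 4β-alkoxy) | CCOCCO[C@H]1c2c(OCc3ccccc3)cc(OCc3ccccc3)c(Br)c2O[C@H](c2ccc(OCc3ccccc3)cc2)[C@@H]1OCc1ccccc1 | intermediate
21 | (2R)-3-{4,6-bis(benzyloxy)-3-bromo-2-hydroxy-5-[3,5,7,4'-tetra-O-benzyl-8-bromo-(−)-epiafzelechin-4β-yl]phenyl}-2-[(tert-butyldimethylsilyl)oxy]-N-methoxy-N-methylpropanamide (upper unit 2R,3R, C4–aryl bond trans to C3–O) | CON(C)C(=O)[C@H](O[Si](C)(C)C(C)(C)C)Cc1c(O)c(Br)c(OCc2ccccc2)c([C@H]2c3c(OCc4ccccc4)cc(OCc4ccccc4)c(Br)c3O[C@H](c3ccc(OCc4ccccc4)cc3)[C@@H]2OCc2ccccc2)c1OCc1ccccc1 | intermediate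
22 | 5-bromo-2,3-dihydroxybenzaldehyde | O=Cc1cc(Br)cc(O)c1O | starting material
23 | 2,3-bis(benzyloxy)-5-bromobenzaldehyde | O=Cc1cc(Br)cc(OCc2ccccc2)c1OCc1ccccc1 | intermediate
24 | 2,3-bis(benzyloxy)-5-bromophenyl formate | O=COc1cc(Br)cc(OCc2ccccc2)c1OCc1ccccc1 | intermediate
25 | 2,3-bis(benzyloxy)-5-bromophenol | Oc1cc(Br)cc(OCc2ccccc2)c1OCc1ccccc1 | intermediate
26 | [2,3-bis(benzyloxy)-5-bromophenoxy](tert-butyl)dimethylsilane | CC(C)(C)[Si](C)(C)Oc1cc(Br)cc(OCc2ccccc2)c1OCc1ccccc1 | intermediate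
27 | {3,4-bis(benzyloxy)-5-[(tert-butyldimethylsilyl)oxy]phenyl}magnesium bromide | CC(C)(C)[Si](C)(C)Oc1cc([Mg]Br)cc(OCc2ccccc2)c1OCc1ccccc1 | intermediate
28 | chelated tetrahedral adduct of 21 and 27: bromomagnesium alkoxide of the N-methoxy-N-methyl hemiaminal, ring A phenol as chloromagnesium salt, (2R) at the silyloxy carbon, new carbon unassigned, upper unit as in 21 | CON(C)C(O[Mg]Br)(c1cc(O[Si](C)(C)C(C)(C)C)c(OCc2ccccc2)c(OCc2ccccc2)c1)[C@H](O[Si](C)(C)C(C)(C)C)Cc1c(O[Mg]Cl)c(Br)c(OCc2ccccc2)c([C@H]2c3c(OCc4ccccc4)cc(OCc4ccccc4)c(Br)c3O[C@H](c3ccc(OCc4ccccc4)cc3)[C@@H]2OCc2ccccc2)c1OCc1ccccc1 | intermediate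
29 | (2R)-1-[3,4-bis(benzyloxy)-5-[(tert-butyldimethylsilyl)oxy]phenyl]-3-{4,6-bis(benzyloxy)-3-bromo-2-hydroxy-5-[3,5,7,4'-tetra-O-benzyl-8-bromo-(−)-epiafzelechin-4β-yl]phenyl}-2-[(tert-butyldimethylsilyl)oxy]propan-1-one | O=C(c1cc(O[Si](C)(C)C(C)(C)C)c(OCc2ccccc2)c(OCc2ccccc2)c1)[C@H](O[Si](C)(C)C(C)(C)C)Cc1c(O)c(Br)c(OCc2ccccc2)c([C@H]2c3c(OCc4ccccc4)cc(OCc4ccccc4)c(Br)c3O[C@H](c3ccc(OCc4ccccc4)cc3)[C@@H]2OCc2ccccc2)c1OCc1ccccc1 | intermediate
30 | lower-unit 2-aryl-3,4-dihydrochromenylium trifluoromethanesulfonate: (3R)-3-silyloxy oxocarbenium ion of ring C with ring B on C2 and the 4β-linked upper unit on C6 | CC(C)(C)[Si](C)(C)Oc1cc(C2=[O+]c3c(Br)c(OCc4ccccc4)c([C@H]4c5c(OCc6ccccc6)cc(OCc6ccccc6)c(Br)c5O[C@H](c5ccc(OCc6ccccc6)cc5)[C@@H]4OCc4ccccc4)c(OCc4ccccc4)c3C[C@H]2O[Si](C)(C)C(C)(C)C)cc(OCc2ccccc2)c1OCc1ccccc1.[O-]S(=O)(=O)C(F)(F)F | intermediate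
31 | 3,5,7,4'-tetra-O-benzyl-8-bromo-(−)-epiafzelechin-(4β→6)-[5,7,4',5'-tetra-O-benzyl-8-bromo-3,3'-bis-O-(tert-butyldimethylsilyl)-(−)-epigallocatechin] (both units 2R,3R, 2,3-cis; upper 3,4-trans) | CC(C)(C)[Si](C)(C)Oc1cc([C@H]2Oc3c(Br)c(OCc4ccccc4)c([C@H]4c5c(OCc6ccccc6)cc(OCc6ccccc6)c(Br)c5O[C@H](c5ccc(OCc6ccccc6)cc5)[C@@H]4OCc4ccccc4)c(OCc4ccccc4)c3C[C@H]2O[Si](C)(C)C(C)(C)C)cc(OCc2ccccc2)c1OCc1ccccc1 | intermediate
32 | 3,5,7,4'-tetra-O-benzyl-8-bromo-(−)-epiafzelechin-(4β→6)-[5,7,4',5'-tetra-O-benzyl-8-bromo-(−)-epigallocatechin] (lower 3-OH and 3'-OH free) | Oc1cc([C@H]2Oc3c(Br)c(OCc4ccccc4)c([C@H]4c5c(OCc6ccccc6)cc(OCc6ccccc6)c(Br)c5O[C@H](c5ccc(OCc6ccccc6)cc5)[C@@H]4OCc4ccccc4)c(OCc4ccccc4)c3C[C@H]2O)cc(OCc2ccccc2)c1OCc1ccccc1 | intermediate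
33 | 3,4,5-tris(benzyloxy)benzoic acid | OC(=O)c1cc(OCc2ccccc2)c(OCc2ccccc2)c(OCc2ccccc2)c1 | starting material
34 | 3,5,7,4'-tetra-O-benzyl-8-bromo-(−)-epiafzelechin-(4β→6)-[5,7,4',5'-tetra-O-benzyl-8-bromo-(−)-epigallocatechin 3,3'-bis-O-(3,4,5-tris(benzyloxy)benzoate)] | O=C(Oc1cc([C@H]2Oc3c(Br)c(OCc4ccccc4)c([C@H]4c5c(OCc6ccccc6)cc(OCc6ccccc6)c(Br)c5O[C@H](c5ccc(OCc6ccccc6)cc5)[C@@H]4OCc4ccccc4)c(OCc4ccccc4)c3C[C@H]2OC(=O)c2cc(OCc3ccccc3)c(OCc3ccccc3)c(OCc3ccccc3)c2)cc(OCc2ccccc2)c1OCc1ccccc1)c1cc(OCc2ccccc2)c(OCc2ccccc2)c(OCc2ccccc2)c1 | intermediate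
35 | (−)-epiafzelechin-(4β→6)-(−)-epigallocatechin 3,3'-di-O-gallate (CNP0290965.1; upper unit 2R,3R,4S, lower unit 2R,3R) | O=C(Oc1cc([C@H]2Oc3cc(O)c([C@H]4c5c(O)cc(O)cc5O[C@H](c5ccc(O)cc5)[C@@H]4O)c(O)c3C[C@H]2OC(=O)c2cc(O)c(O)c(O)c2)cc(O)c1O)c1cc(O)c(O)c(O)c1 | target

Total step count: 20. Longest linear sequence: 15 steps (1–4, 7–11, 12, 16–20).

Steps most likely to fail

Step 17. The process at risk is acid-induced heterolysis of the C4–C6 interflavan bond with silane capture of the resulting cation, together with incomplete facial selectivity in the hydride transfer. The fallback replaces the oxocarbenium reduction by a stepwise reduction and an SN2 ring closure; it sets out from 29 and comes back at 32. HF·pyridine removes both silyl ethers to give the α-hydroxy ketone F1. Zn(BH4)2 in Et2O at −20 °C should reduce it under chelation control to the anti (1S,2R) 1,2-diol F2. HC(OEt)3 and PPTS in 1,2-dichloroethane at 60 °C turn the diol into its cyclic orthoformate, which the ring A phenol opens at the benzylic carbon with inversion to give the 2,3-cis flavan 3-O-formate F3. K2CO3 in MeOH then gives 32.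

Step 12. The process at risk is O-alkylation of the free phenol and binding of the silyl triflate by the N-methoxy amide, which slow the C-alkylation at the doubly flanked position and let 20 condense with itself through its C6. The fallback couples at the lactone stage and opens the ring afterwards; it sets out from 20 and 10 and comes back at 21. Lactone 10 has no free OH, no amide and one free ring position. It is joined to 20 with BF3·OEt2 in CH2Cl2 at −40 → 0 °C to give the dimeric lactone F4, and the aminolysis of step 6 (MeNH(OMe)·HCl, i-PrMgCl) then opens F4 to 21.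

Step 3. The process at risk is sluggish epoxide opening by the doubly ortho-substituted aryl nucleophile, with competing attack on the ester and halohydrin formation. The fallback sets the C3 centre by asymmetric hydrogenation, not from the chiral pool; it sets out from 3 and comes back at 9. Bromine–lithium exchange (n-BuLi, THF, −78 °C) and DMF give the aldehyde F5. A Horner–Wadsworth–Emmons reaction with methyl 2-acetoxy-2-(dimethoxyphosphoryl)acetate (LiCl, DBU, MeCN) gives the (Z)-enol acetate F6. Hydrogenation with [Rh(cod)((R,R)-Et-DuPhos)]OTf (the ligand antipode being chosen to give 2R) should give the (2R)-acetoxy ester F7. The conditions of step 4 then remove acetate and MOM and lactonise to 9.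

Further compounds
F1 | step 17 | (2R)-1-[3,4-bis(benzyloxy)-5-hydroxyphenyl]-3-{4,6-bis(benzyloxy)-3-bromo-2-hydroxy-5-[3,5,7,4'-tetra-O-benzyl-8-bromo-(−)-epiafzelechin-4β-yl]phenyl}-2-hydroxypropan-1-one | O=C(c1cc(O)c(OCc2ccccc2)c(OCc2ccccc2)c1)[C@H](O)Cc1c(O)c(Br)c(OCc2ccccc2)c([C@H]2c3c(OCc4ccccc4)cc(OCc4ccccc4)c(Br)c3O[C@H](c3ccc(OCc4ccccc4)cc3)[C@@H]2OCc2ccccc2)c1OCc1ccccc1
F2 | step 17 | (1S,2R)-1-[3,4-bis(benzyloxy)-5-hydroxyphenyl]-3-{4,6-bis(benzyloxy)-3-bromo-2-hydroxy-5-[3,5,7,4'-tetra-O-benzyl-8-bromo-(−)-epiafzelechin-4β-yl]phenyl}propane-1,2-diol (anti) | O[C@@H](c1cc(O)c(OCc2ccccc2)c(OCc2ccccc2)c1)[C@H](O)Cc1c(O)c(Br)c(OCc2ccccc2)c([C@H]2c3c(OCc4ccccc4)cc(OCc4ccccc4)c(Br)c3O[C@H](c3ccc(OCc4ccccc4)cc3)[C@@H]2OCc2ccccc2)c1OCc1ccccc1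
F3 | step 17 | 3,5,7,4'-tetra-O-benzyl-8-bromo-(−)-epiafzelechin-(4β→6)-[5,7,4',5'-tetra-O-benzyl-8-bromo-(−)-epigallocatechin 3-O-formate] | Oc1cc([C@H]2Oc3c(Br)c(OCc4ccccc4)c([C@H]4c5c(OCc6ccccc6)cc(OCc6ccccc6)c(Br)c5O[C@H](c5ccc(OCc6ccccc6)cc5)[C@@H]4OCc4ccccc4)c(OCc4ccccc4)c3C[C@H]2OC=O)cc(OCc2ccccc2)c1OCc1ccccc1
F4 | step 12 | (3R)-5,7-bis(benzyloxy)-8-bromo-3-[(tert-butyldimethylsilyl)oxy]-6-[3,5,7,4'-tetra-O-benzyl-8-bromo-(−)-epiafzelechin-4β-yl]chroman-2-one | O=C1Oc2c(Br)c(OCc3ccccc3)c([C@H]3c4c(OCc5ccccc5)cc(OCc5ccccc5)c(Br)c4O[C@H](c4ccc(OCc5ccccc5)cc4)[C@@H]3OCc3ccccc3)c(OCc3ccccc3)c2C[C@H]1O[Si](C)(C)C(C)(C)C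
F5 | step 3 | 4,6-bis(benzyloxy)-3-bromo-2-(methoxymethoxy)benzaldehyde | O=Cc1c(OCOC)c(Br)c(OCc2ccccc2)cc1OCc1ccccc1
F6 | step 3 | methyl (Z)-2-acetoxy-3-[4,6-bis(benzyloxy)-3-bromo-2-(methoxymethoxy)phenyl]prop-2-enoate | COC(=O)/C(OC(C)=O)=C/c1c(OCOC)c(Br)c(OCc2ccccc2)cc1OCc1ccccc1
F7 | step 3 | methyl (2R)-2-acetoxy-3-[4,6-bis(benzyloxy)-3-bromo-2-(methoxymethoxy)phenyl]propanoate | COC(=O)[C@H](OC(C)=O)Cc1c(OCOC)c(Br)c(OCc2ccccc2)cc1OCc1ccccc1
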